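## Retrosynthetic overview
1. Z-ylidene C5=C1′: a late, protecting-group-free vinylogous aldol–elimination joins unprotected 3-methyltetronic acid to the (R)-α-methyl aldehyde 12.
2. C5–C6 bond (sp3–sp2, at the E-trisubstituted alkene): Ni-electrocatalytic decarboxylative alkenylation couples chiral acid 10 with (E)-alkenyl iodide 7. This is the main fragment union.
3. Acid 10: visible-light Giese addition of the Roche-ester-derived bromide 8 to acrylic acid. The only stereocentre is purchased in 8.
4. Iodide 7: 3-furyllithium + 4-bromofurfural, ionic deoxygenation, Negishi coupling with pent-3-ynylzinc, then hydrozirconation–iodination.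
5. Rings: none is constructed. Both furans and the butenolide are bought intact and only linked.

Assumption: 2, 5, 8 and 13 are treated as catalogue chemicals (8 is the commercial bromide made from (R)-Roche ester); the SMILES was read as R at the stereocentre, Z at the ylidene and E at the chain alkene.

## Route

**Step 1**
Reactants: 1 3-bromofuran; 2 4-bromofuran-2-carbaldehyde
Product: 3 (4-bromofuran-2-yl)(furan-3-yl)methanol (racemic)
Conditions: 1, n-BuLi, THF, −78 °C, 30 min; then 2, −78 °C; aq. NH4Cl
Reagents that add atoms: none
Why: Br/Li exchange gives 3-furyllithium, stable at −78 °C, and its 1,2-carbonyl addition is far faster than exchange with the C4–Br of 2; the racemic carbinol centre is erased in step 2.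

**Step 2**
Reactants: 3
Product: 4 4-bromo-2-(furan-3-ylmethyl)furan
Conditions: Et3SiH (4 equiv), TFA (3 equiv), CH2Cl2, −30 → 0 °C, slow addition of 3
Reagents that add atoms: none (hydride only)
Why: Ionic hydrogenation, in which acid ionises the doubly furyl-stabilised carbinol and excess silane traps the cation before it can alkylate a furan; the C–Br bond is untouched.

**Step 3**
Reactants: 4; 5 5-bromopent-2-yne
Product: 6 2-(furan-3-ylmethyl)-4-(pent-3-yn-1-yl)furan
Conditions: 5, Zn dust, LiCl, THF, 50 °C; then 4, Pd(OAc)2 (2 mol %), SPhos (4 mol %), THF, rt → 50 °C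
Reagents that add atoms: none
Why: Negishi sp3–sp2 coupling of a primary alkylzinc with a 3-bromofuran; the bulky biaryl phosphine suppresses β-hydride elimination, and the internal alkyne and both furans are inert.

**Step 4**
Reactants: 6
Product: 7 2-(furan-3-ylmethyl)-4-[(3E)-4-iodopent-3-en-1-yl]furan
Conditions: Cp2Zr(H)Cl (2.2 equiv), THF, rt → 40 °C; I2, THF, −78 → 0 °C; aq. Na2S2O3/NaHCO3
Reagents that add atoms: iodine, II
Why: Syn hydrozirconation with excess Schwartz reagent equilibrates Zr to the less hindered, methyl-bearing alkyne carbon (about 9:1), and iodinolysis with retention gives the E-iodide; the minor regioisomer is removed by chromatography.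

**Step 5**
Reactants: 8 methyl (2S)-3-bromo-2-methylpropanoate (1.5 equiv); 9 acrylic acid
Product: 10 (5R)-6-methoxy-5-methyl-6-oxohexanoic acid
Conditions: (TMS)3SiH (1.3 equiv), 4CzIPN (1 mol %), K2HPO4, MeCN, 450 nm LEDs, rt, Ar; NaHCO3 extraction, then acidify
Reagents that add atoms: none (all heavy atoms come from 8 and 9)
Why: Photochemical silyl-radical Giese reaction, in which Br abstraction gives a primary radical next to (not at) the stereocentre, it adds to acrylic acid and Si–H quenches the adduct radical; the near-neutral medium avoids the E1cB loss of HBr to methacrylate that would racemise 8, and the excess of 8 offsets competing hydrosilylation of 9.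

**Step 6 (key fragment union)**
Reactants: 10 (1.8 equiv); 7 (1.0 equiv)
Product: 11 methyl (2R,6E)-9-[5-(furan-3-ylmethyl)furan-3-yl]-2,6-dimethylnon-6-enoate
Conditions: 10, N-hydroxyphthalimide, DIC, DMAP (cat.), DMF, rt; then 7, NiCl2·6H2O (15 mol %), 2,2′-bipyridine (15 mol %), AgNO3 (0.3 equiv), DMF, undivided cell, Mg(+)/RVC(−), constant current, about 3 F/mol, rt, Ar
Reagents that add atoms: none
Why: Ni-electrocatalytic decarboxylative alkenylation (reductive cross-electrophile coupling), in which cathodically generated low-valent Ni inserts into C–I with retention and reduces the in-situ redox-active ester to CO2 and a primary radical; that radical lies three carbons from the stereocentre with no alkene in cyclisation range, reductive elimination forms C5–C6 with E geometry intact, and the sacrificial Mg anode keeps the cell below the oxidation potential of the furans.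

**Step 7**
Reactants: 11
Product: 12 (2R,6E)-9-[5-(furan-3-ylmethyl)furan-3-yl]-2,6-dimethylnon-6-enal
Conditions: DIBAL-H (1.15 equiv), CH2Cl2, −78 °C; MeOH quench at −78 °C, Rochelle salt; used crude
Reagents that add atoms: none (hydride only)
Why: Partial ester reduction through the tetrahedral aluminium hemiacetal, which is stable at −78 °C; the cold, non-basic work-up and immediate use keep the α-methyl centre R.

**Step 8**
Reactants: 12; 13 4-hydroxy-3-methylfuran-2(5H)-one (3-methyltetronic acid, 1.5 equiv)
Product: 14 target, (5Z)-5-{(2R,6E)-9-[5-(furan-3-ylmethyl)furan-3-yl]-2,6-dimethylnon-6-en-1-ylidene}-4-hydroxy-3-methylfuran-2(5H)-one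
Conditions: 13, TBSOTf (3.2 equiv), Et3N (3.0 equiv), CH2Cl2, 0 °C; 12, −78 °C, 2 h; DBU (5 equiv), −78 °C → rt; KF, MeOH; citric acid to pH 4
Reagents that add atoms: none (silicon is fully removed)
Why: Proposed new method: a protecting-group-free vinylogous Mukaiyama aldol–E1cB condensation of an unprotected 3-alkyltetronic acid, in which double O-silylation (acidic 4-OH, then soft enolisation of C5–H) transiently turns 13 into the very electron-rich 2,4-bis(silyloxy)-3-methylfuran; its only free α-carbon (C5) adds to the silyl-triflate-activated aldehyde at −78 °C, with no free amine left to enolise it, so C2′ stays R; DBU then removes the now acidic C5–H of the neutral 4-silyloxybutenolide and expels silanolate, erasing the aldol stereocentres, while A(1,3) strain against the 4-OSi group steers the alkene to Z; fluoride and mild acid cleave the vinylogous silyl ester to release the free tetronic acid; the closest known reaction type is the one-pot silyl triflate/amine vinylogous aldol followed by DBU β-elimination on simple butenolides and 4-O-alkyl tetronates, which to my knowledge has not been shown on a free tetronic acid with silicon acting as a traceless protecting and activating group.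

## Compound list
1 | 3-bromofuran | Brc1ccoc1 | starting material
2 | 4-bromofuran-2-carbaldehyde | O=Cc1cc(Br)co1 | starting material
3 | (4-bromofuran-2-yl)(furan-3-yl)methanol (racemic) | OC(c1ccoc1)c1cc(Br)co1 | intermediate
4 | 4-bromo-2-(furan-3-ylmethyl)furan | Brc1coc(Cc2ccoc2)c1 | intermediate
5 | 5-bromopent-2-yne | CC#CCCBr | starting material
6 | 2-(furan-3-ylmethyl)-4-(pent-3-yn-1-yl)furan | CC#CCCc1coc(Cc2ccoc2)c1 | intermediate
7 | 2-(furan-3-ylmethyl)-4-[(3E)-4-iodopent-3-en-1-yl]furan | I/C(C)=C/CCc1coc(Cc2ccoc2)c1 | intermediate
8 | methyl (2S)-3-bromo-2-methylpropanoate | COC(=O)[C@H](C)CBr | starting material (chiral pool)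
9 | acrylic acid | C=CC(=O)O | starting material
10 | (5R)-6-methoxy-5-methyl-6-oxohexanoic acid | COC(=O)[C@H](C)CCCC(=O)O | intermediate
11 | methyl (2R,6E)-9-[5-(furan-3-ylmethyl)furan-3-yl]-2,6-dimethylnon-6-enoate | COC(=O)[C@H](C)CCC/C(C)=C/CCc1coc(Cc2ccoc2)c1 | intermediate
12 | (2R,6E)-9-[5-(furan-3-ylmethyl)furan-3-yl]-2,6-dimethylnon-6-enal | O=C[C@H](C)CCC/C(C)=C/CCc1coc(Cc2ccoc2)c1 | intermediate
13 | 4-hydroxy-3-methylfuran-2(5H)-one | CC1=C(O)COC1=O | starting material
14 | (5Z)-5-{(2R,6E)-9-[5-(furan-3-ylmethyl)furan-3-yl]-2,6-dimethylnon-6-en-1-ylidene}-4-hydroxy-3-methylfuran-2(5H)-one | CC1=C(O)/C(=C/[C@H](C)CCC/C(C)=C/CCc2coc(Cc3ccoc3)c2)OC1=O | target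

## Summary
Total steps: 8. Longest linear sequence: 7 (steps 1, 2, 3, 4, 6, 7, 8).

Steps most likely to fail:
1. **Step 8 (proposed new step).**
   - Risks: early loss of the 4-O-silyl group could stall the elimination, retro-aldol could compete, or 12 could epimerise.
   - Fallback (known chemistry, +3 steps): O-methylate 13 to 4-methoxy-3-methylfuran-2(5H)-one and add its LDA-derived C5 anion to 12 at −78 °C. Mesylate and eliminate (MsCl/Et3N, then DBU) to the Z-ylidene tetronate, then demethylate with a lithium thiolate or LiCl in a dipolar aprotic solvent.
2. **Step 6.**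
   - Risks: the gem-methyl alkenyl iodide is hindered, so protodeiodination or alkenyl homocoupling may dominate.
   - Fallback: replace the radical union with a two-electron B-alkyl Suzuki–Miyaura coupling. Vinylate 8 to methyl (R)-2-methylpent-4-enoate, hydroborate it with 9-BBN, and couple the borane with 7 under Pd(dppf)Cl2/Cs2CO3.
3. **Step 4.**
   - Risks: methyl versus CH2CH2-furyl regioselectivity may be insufficient, or the iodide isomers may not separate.
   - Fallback (+1 step): build the alkene before attaching the furans. Hydrozirconate and iodinate pent-3-yn-1-ol to the well-characterised, purifiable (E)-4-iodopent-3-en-1-ol, and couple it with 10 under the step 6 conditions. Convert the OH to the iodide and then the alkylzinc, and finish with a Negishi coupling to bromide 4 to reach 11.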